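**Retrosynthetic overview**

- The strategy rests on ring A: its carbons C2', C3', C4' and C6' carry oxygen in four different states (free OH, (S)-2-methylbutanoate, free OH, OMe), set around C1' (cinnamoyl) and C5' (H).
- Endgame: cleavage of a 4'-O-tert-butyl ether, preceded by oxidation of a C1' allylic carbinol and removal of its silyl group.
- Key disconnection: ring A is split into a 4-acyloxy-3-tert-butoxycyclobutenone (C2', C3', C4', C5') and a methyl ynol ether (C1', C6', masked cinnamoyl chain). Bonds C1'–C2' and C5'–C6' are formed and the ring closes at C2'–C3'.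
- The cyclobutenone comes from di-tert-butyl squarate (reduction, 1,3-carbonyl transposition, second reduction, esterification). The ynol ether comes from lithium methoxyacetylide and cinnamaldehyde, then silylation.
- Ring A is the only ring formed; the phenyl ring arrives with cinnamaldehyde.

Key step: step 7

Assumption: di-tert-butyl squarate 1 is bought as such, because plain esterification of squaric acid does not give the tert-butyl diester. The ring carbinol carbon of the cyclobutenone and the carbinol carbon of the ynol ether are used as racemates, since both end as sp2 carbons.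

**Route**

Step 1
Reactants: 1 di-tert-butyl squarate (3,4-di-tert-butoxycyclobut-3-ene-1,2-dione)
Product: 2 2,3-di-tert-butoxy-4-hydroxycyclobut-2-en-1-one (racemic)
Conditions: LiAlH(OtBu)3, THF, −78 → −20 °C; aq. potassium sodium tartrate
Reagents that add atoms: none
Why: Chemoselective 1,2-hydride reduction of one of the two equivalent vinylogous ester carbonyls by a bulky, mild aluminium hydride should stop at the mono-carbinol, whose stereocenter is racemic and is erased in step 2.

Step 2
Reactants: 2 2,3-di-tert-butoxy-4-hydroxycyclobut-2-en-1-one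
Product: 3 tert-butyl semisquarate (3-tert-butoxycyclobut-3-ene-1,2-dione)
Conditions: (CF3CO)2O, CH2Cl2, −78 → −20 °C; cold aq. NaHCO3
Reagents that add atoms: none
Why: O-Trifluoroacetylation makes the hydroxyl a leaving group, ionization gives the tert-butoxy-stabilized cyclobutenyl cation, and loss of the tert-butyl group from the oxocarbenium carbon next to the ketone leaves the 1,2-dione (the 1,3-carbonyl transposition by which squarate adducts are turned into cyclobutenediones).

Step 3
Reactants: 3 tert-butyl semisquarate
Product: 4 3-tert-butoxy-4-hydroxycyclobut-2-en-1-one (racemic)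
Conditions: LiAlH(OtBu)3 (1 equiv), THF, −78 °C; aq. potassium sodium tartrate
Reagents that add atoms: none
Why: Regioselective 1,2-hydride reduction: the carbonyl attached to the tert-butoxy-bearing carbon is a plain ketone while the other is a deactivated vinylogous ester carbonyl, so hydride should add to the former only, and the racemic carbinol center becomes aromatic C3' in step 7.

Step 4
Reactants: 4 3-tert-butoxy-4-hydroxycyclobut-2-en-1-one; 5 (S)-2-methylbutanoic acid
Product: 6 2-tert-butoxy-4-oxocyclobut-2-en-1-yl (S)-2-methylbutanoate (both configurations at the ring carbon)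
Conditions: DCC, DMAP (cat.), CH2Cl2, 0 °C
Reagents that add atoms: none
Why: Steglich esterification through the acylpyridinium ion avoids a ketene pathway, so the (S)-α-carbon of the acid should be retained; no new stereocenter is formed and the two ring epimers converge in step 7.

Step 5
Reactants: 7 chloroacetaldehyde dimethyl acetal; 8 (E)-cinnamaldehyde
Product: 10 (E)-1-methoxy-5-phenylpent-4-en-1-yn-3-ol (racemic), via lithium methoxyacetylide 9 (not isolated)
Conditions: Et2NH, n-BuLi, THF, 0 °C (LiNEt2, 3 equiv); 7, 0 °C; then 8, −78 °C; aq. NaHCO3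
Reagents that add atoms: none
Why: Base-induced double elimination of the chloroacetal (loss of methoxide, then chloride) and deprotonation give the lithium alkoxyacetylide, which adds 1,2 to the aldehyde (acetylide carbonyl addition); the racemic carbinol center becomes the ketone carbon in step 9.

Step 6
Reactants: 10 (E)-1-methoxy-5-phenylpent-4-en-1-yn-3-ol
Product: 11 (E)-tert-butyl[(1-methoxy-5-phenylpent-4-en-1-yn-3-yl)oxy]dimethylsilane (racemic)
Conditions: TBSCl, imidazole, DMF, 0 °C → rt; chromatography on Et3N-deactivated silica
Reagents that add atoms: tert-butyldimethylsilyl chloride (TBSCl), CC(C)(C)[Si](C)(C)Cl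
Why: Imidazole-mediated O-silylation under basic conditions caps the carbinol without the acid that would trigger Meyer–Schuster-type rearrangement of an alkoxyethynyl carbinol.

Step 7
Reactants: 6 2-tert-butoxy-4-oxocyclobut-2-en-1-yl (S)-2-methylbutanoate; 11 (E)-tert-butyl[(1-methoxy-5-phenylpent-4-en-1-yn-3-yl)oxy]dimethylsilane
Product: 16 6-tert-butoxy-3-[(E)-1-(tert-butyldimethylsilyloxy)-3-phenylprop-2-en-1-yl]-2-hydroxy-4-methoxyphenyl (S)-2-methylbutanoate (two epimers at the carbinol carbon), via acyloxyvinylketene 12 (not isolated), via 4-vinylcyclobutenone 13 (not isolated), via dienylketene 14 (not isolated), via 6-acyloxycyclohexa-2,4-dienone 15 (not isolated)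
Conditions: 11 (1.5 equiv), toluene (degassed), 80 → 110 °C
Reagents that add atoms: none
Why: Proposed new method: the closest known reaction type is the Danheiser benzannulation of cyclobutenones with alkoxyalkynes, together with the thermal ring opening of 4-oxygenated 3-alkoxycyclobutenones known from squarate chemistry; a 4-acyloxy-3-alkoxycyclobutenone has not been used as the partner, so the step is put forward on mechanistic grounds. Heating should open 6 by conrotatory 4π electrocyclic ring opening, the acyloxy group turning outward, to vinylketene 12, whose electrophilic carbonyl carbon is attacked by the nucleophilic β-carbon of ynol ether 11 in a regioselective [2+2] cycloaddition that forms the C1'–C2' and C5'–C6' bonds and gives 4-vinylcyclobutenone 13. Reversible 4π opening of 13 gives dienylketene 14, and ring A closes by thermal disrotatory 6π electrocyclization between the ketene carbon (C2') and the acyloxy-bearing terminus (C3') to dienone 15, which aromatizes by tautomerization. No new stereocenter is set: the ring carbon of 6 and the sp3 carbon of 15 become aromatic, the carbinol carbon of 11 is carried through as a racemate, and the neutral thermal conditions leave the (S)-α-carbon of the ester untouched. The selectivity needed is the orientation of the [2+2] step, and the oxygen-induced polarization of the ynol ether secures it, placing the side chain at C1' between the new 2'-hydroxyl and the 6'-methoxy group. All atoms of both partners are kept, and the alkyne is used in excess so that the vinylketene is trapped by it and not by the product phenol.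

Step 8
Reactants: 16 6-tert-butoxy-3-[(E)-1-(tert-butyldimethylsilyloxy)-3-phenylprop-2-en-1-yl]-2-hydroxy-4-methoxyphenyl (S)-2-methylbutanoate
Product: 17 6-tert-butoxy-2-hydroxy-3-[(E)-1-hydroxy-3-phenylprop-2-en-1-yl]-4-methoxyphenyl (S)-2-methylbutanoate (two epimers at the carbinol carbon)
Conditions: TBAF, AcOH (1:1), THF, 0 °C → rt; neutral work-up, crude used at once
Reagents that add atoms: none
Why: Fluoride-mediated cleavage of the silyl ether, buffered with acetic acid so that the 3'-ester should not migrate to the neighbouring 2'-oxygen and the doubly activated carbinol should not ionize.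

Step 9
Reactants: 17 6-tert-butoxy-2-hydroxy-3-[(E)-1-hydroxy-3-phenylprop-2-en-1-yl]-4-methoxyphenyl (S)-2-methylbutanoate
Product: 18 6-tert-butoxy-3-[(E)-cinnamoyl]-2-hydroxy-4-methoxyphenyl (S)-2-methylbutanoate (4'-O-tert-butyl ether of the target)
Conditions: MnO2 (activated, excess), CH2Cl2, rt
Reagents that add atoms: none
Why: MnO2 oxidation is selective for allylic and benzylic alcohols, and this carbinol is both; it removes the carbinol stereocenter (the epimers converge) and gives the hydrogen-bonded 2'-hydroxy enone.

Step 10
Reactants: 18 6-tert-butoxy-3-[(E)-cinnamoyl]-2-hydroxy-4-methoxyphenyl (S)-2-methylbutanoate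
Product: 19 3-[(E)-cinnamoyl]-2,6-dihydroxy-4-methoxyphenyl (S)-2-methylbutanoate (CNP0173852.1)
Conditions: CF3CO2H/CH2Cl2 (1:4), 0 °C, short reaction time
Reagents that add atoms: none
Why: Acidolysis of the aryl tert-butyl ether (loss of the tert-butyl cation as isobutene) at 0 °C should leave the aryl ester, its (S)-α-carbon, the enone and the methyl ether in place.

**Compound list**

1 | di-tert-butyl squarate (3,4-di-tert-butoxycyclobut-3-ene-1,2-dione) | CC(C)(C)OC1=C(OC(C)(C)C)C(=O)C1=O | starting material
2 | 2,3-di-tert-butoxy-4-hydroxycyclobut-2-en-1-one (racemic) | CC(C)(C)OC1=C(OC(C)(C)C)C(=O)C1O | intermediate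
3 | tert-butyl semisquarate (3-tert-butoxycyclobut-3-ene-1,2-dione) | CC(C)(C)OC1=CC(=O)C1=O | intermediate
4 | 3-tert-butoxy-4-hydroxycyclobut-2-en-1-one (racemic) | CC(C)(C)OC1=CC(=O)C1O | intermediate
5 | (S)-2-methylbutanoic acid | CC[C@H](C)C(=O)O | starting material
6 | 2-tert-butoxy-4-oxocyclobut-2-en-1-yl (S)-2-methylbutanoate (either ring configuration) | CC[C@H](C)C(=O)OC1C(=O)C=C1OC(C)(C)C | intermediate
7 | chloroacetaldehyde dimethyl acetal | COC(CCl)OC | starting material
8 | (E)-cinnamaldehyde | O=C/C=C/c1ccccc1 | starting material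
9 | lithium methoxyacetylide (not isolated) | COC#C[Li] | intermediate
10 | (E)-1-methoxy-5-phenylpent-4-en-1-yn-3-ol (racemic) | COC#CC(O)/C=C/c1ccccc1 | intermediate
11 | (E)-tert-butyl[(1-methoxy-5-phenylpent-4-en-1-yn-3-yl)oxy]dimethylsilane (racemic) | COC#CC(O[Si](C)(C)C(C)(C)C)/C=C/c1ccccc1 | intermediate
12 | acyloxyvinylketene from ring opening of 6 (not isolated) | CC[C@H](C)C(=O)O/C=C(\OC(C)(C)C)C=C=O | intermediate
13 | 4-vinylcyclobutenone from [2+2] addition of 12 to 11 (not isolated) | CC[C@H](C)C(=O)O/C=C(\OC(C)(C)C)C1C(=O)C(C(O[Si](C)(C)C(C)(C)C)/C=C/c2ccccc2)=C1OC | intermediate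
14 | dienylketene from ring opening of 13 (not isolated) | CC[C@H](C)C(=O)O/C=C(\OC(C)(C)C)/C=C(OC)\C(=C=O)C(O[Si](C)(C)C(C)(C)C)/C=C/c1ccccc1 | intermediate
15 | 6-acyloxycyclohexa-2,4-dienone from 6π closure of 14 (not isolated) | CC[C@H](C)C(=O)OC1C(=O)C(C(O[Si](C)(C)C(C)(C)C)/C=C/c2ccccc2)=C(OC)C=C1OC(C)(C)C | intermediate
16 | 6-tert-butoxy-3-[(E)-1-(tert-butyldimethylsilyloxy)-3-phenylprop-2-en-1-yl]-2-hydroxy-4-methoxyphenyl (S)-2-methylbutanoate | CC[C@H](C)C(=O)Oc1c(OC(C)(C)C)cc(OC)c(C(O[Si](C)(C)C(C)(C)C)/C=C/c2ccccc2)c1O | intermediate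
17 | 6-tert-butoxy-2-hydroxy-3-[(E)-1-hydroxy-3-phenylprop-2-en-1-yl]-4-methoxyphenyl (S)-2-methylbutanoate | CC[C@H](C)C(=O)Oc1c(OC(C)(C)C)cc(OC)c(C(O)/C=C/c2ccccc2)c1O | intermediate
18 | 6-tert-butoxy-3-[(E)-cinnamoyl]-2-hydroxy-4-methoxyphenyl (S)-2-methylbutanoate | CC[C@H](C)C(=O)Oc1c(OC(C)(C)C)cc(OC)c(C(=O)/C=C/c2ccccc2)c1O | intermediate
19 | 3-[(E)-cinnamoyl]-2,6-dihydroxy-4-methoxyphenyl (S)-2-methylbutanoate (CNP0173852.1) | CC[C@H](C)C(=O)Oc1c(O)cc(OC)c(C(=O)/C=C/c2ccccc2)c1O | target

**Step count**

Total: 10 steps. Longest linear sequence: 8 steps (steps 1, 2, 3, 4, 7, 8, 9, 10).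

**Steps most likely to fail**

1. Step 7 (the proposed new method).
   - What may go wrong: the vinylogous-ester cyclobutenone may open too slowly; the vinylketene may dimerize or acylate the product phenol; the tert-butyl enol ether may lose isobutene on heating; the benzylic silyl ether next to the new phenol may ionize to an ortho-quinone methide.
   - Fallback, known chemistry only, setting out from cinnamaldehyde 8 and acid 5 and coming back at target 19: ring A is taken from an aromatic starting material and its oxygens are differentiated by two directed ortho-metalations. Commercial 5-methoxyresorcinol is protected (MOMCl, i-Pr2NEt, CH2Cl2) as 1-methoxy-3,5-bis(methoxymethoxy)benzene F1. n-BuLi in THF at 0 °C lithiates the carbon between the two MOM ethers, and B(OMe)3 followed by H2O2/NaOH gives 4-methoxy-2,6-bis(methoxymethoxy)phenol F2. Silylation (TBSCl, imidazole, DMF) gives tert-butyl[4-methoxy-2,6-bis(methoxymethoxy)phenoxy]dimethylsilane F3. A second lithiation (n-BuLi, THF, 0 °C) at the carbon flanked by OMOM and OMe, then addition to 8 at −78 °C, gives the allylic carbinol (E)-1-[3-(tert-butyldimethylsilyloxy)-6-methoxy-2,4-bis(methoxymethoxy)phenyl]-3-phenylprop-2-en-1-ol F4. MnO2 oxidizes it to the silylated chalcone F5, and TBAF/AcOH frees the 3'-phenol of chalcone F6. Steglich esterification with 5 (DCC, DMAP) gives the bis-MOM ester F7, and brief acid treatment (CF3CO2H, wet CH2Cl2, 0 °C) removes both MOM groups to give 19.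

2. Step 8.
   - What may go wrong: the free carbinol, benzylic to a 2,4,6-trioxygenated ring, allylic and ortho to a phenol, may lose water to an ortho-quinone methide that closes to a 2H-chromene; under fluoride the 3'-acyl group may migrate to the 2'-oxygen.
   - Fallback, setting out from 16 and coming back at 18: oxidative desilylation with DDQ (CH2Cl2/pH 7 buffer, 0 °C), a known direct conversion of electron-rich benzylic and allylic silyl ethers into ketones. Hydride abstraction from the carbinol C–H gives a silyloxocarbenium ion that loses the silyl group to water, so the free carbinol 17 is never formed and steps 8 and 9 merge. This fallback makes no compound that the list does not hold (F0).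

3. Step 10.
   - What may go wrong: protic acid may promote oxa-Michael closure of the 2'-hydroxychalcone to a flavanone, tert-butylation of the electron-rich C5' position by the released cation, or acyl migration between the 2'-, 3'- and 4'-oxygens.
   - Fallback, setting out from 18 and coming back at 19: aprotic silyl-transfer dealkylation in place of protic acidolysis. TMSOTf with 2,6-lutidine in CH2Cl2 at 0 °C exchanges the tert-butyl group for trimethylsilyl (isobutene is lost to the hindered base) and silylates the 2'-hydroxyl, giving the 2',4'-bis(trimethylsilyl) ether F8. Hydrolysis in pH 7 phosphate buffer/THF then gives 19.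

**Further compounds**

F1 | step 7 | 1-methoxy-3,5-bis(methoxymethoxy)benzene | COCOc1cc(OC)cc(OCOC)c1
F2 | step 7 | 4-methoxy-2,6-bis(methoxymethoxy)phenol | COCOc1cc(OC)cc(OCOC)c1O
F3 | step 7 | tert-butyl[4-methoxy-2,6-bis(methoxymethoxy)phenoxy]dimethylsilane | COCOc1cc(OC)cc(OCOC)c1O[Si](C)(C)C(C)(C)C
F4 | step 7 | (E)-1-[3-(tert-butyldimethylsilyloxy)-6-methoxy-2,4-bis(methoxymethoxy)phenyl]-3-phenylprop-2-en-1-ol (racemic) | COCOc1cc(OC)c(C(O)/C=C/c2ccccc2)c(OCOC)c1O[Si](C)(C)C(C)(C)C
F5 | step 7 | (E)-1-[3-(tert-butyldimethylsilyloxy)-6-methoxy-2,4-bis(methoxymethoxy)phenyl]-3-phenylprop-2-en-1-one | COCOc1cc(OC)c(C(=O)/C=C/c2ccccc2)c(OCOC)c1O[Si](C)(C)C(C)(C)C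
F6 | step 7 | (E)-1-[3-hydroxy-6-methoxy-2,4-bis(methoxymethoxy)phenyl]-3-phenylprop-2-en-1-one | COCOc1cc(OC)c(C(=O)/C=C/c2ccccc2)c(OCOC)c1O
F7 | step 7 | 3-[(E)-cinnamoyl]-4-methoxy-2,6-bis(methoxymethoxy)phenyl (S)-2-methylbutanoate | CC[C@H](C)C(=O)Oc1c(OCOC)cc(OC)c(C(=O)/C=C/c2ccccc2)c1OCOC
F0 | step 8 | none | none
F8 | step 10 | 3-[(E)-cinnamoyl]-4-methoxy-2,6-bis(trimethylsilyloxy)phenyl (S)-2-methylbutanoate | CC[C@H](C)C(=O)Oc1c(O[Si](C)(C)C)cc(OC)c(C(=O)/C=C/c2ccccc2)c1O[Si](C)(C)C
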